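**Overview** (cembrane numbering: C1 bears the acrylate, C3 the carbinol, C4=C5 the alkene, C7 the acetate, the oxolane oxygen joins C8 and C11, C12 is the tertiary carbinol)

- Retrosynthesis: after removing the acetate and the C3 hydride, the C8–O(oxolane) and C12–OH bonds are cut together, back to a 14-membered 7,8:11,12-bis-oxirane. The carbocycle is then cut at C3–C4 and the chain at C1–C15, C1=C2, C13–C14 and C5–C6.
- Forward: the chain grows from geranyl bromide (C5–C6, then C13–C14, C1=C2, C1–C15), the carbocycle closes at C3–C4, both oxiranes are added, and the oxolane forms last across the ring (15-oxabicyclo[10.2.1]pentadecane core).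
- Enabling feature: the ring oxygen spans C8 and C11 with oxygen on both flanking carbons (C7, C12), and the carbons that receive the new C–O bonds (C8, C12) are the methyl-bearing tertiary carbons of a head-to-tail E,E-1,5-diene. The 7R,8S,11R,12S array on a cis-2,5-oxolane is exactly anti addition to both alkenes.
- Stereochemistry: C1 from an amine-catalysed Michael addition; C7, C8, C11 and C12 from a double Shi epoxidation relayed stereospecifically by the zip; C3 from a CBS reduction; alkene geometry from geranyl bromide, syn hydrozirconation and E-selective SeO2 oxidation.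

Key step: step 15

Assumption: the usual face-selectivity models are taken to hold on this substrate (R,R-oxiranes from E-trisubstituted alkenes with the D-fructose-derived Shi ketone; the 2-methylalkenyl arm as the large group in the CBS model; one face of the E-iminium ion shielded by the silyl prolinol ether).

**Route**

Step 1
Reactants: 1 geranyl bromide; 2 1-propynylmagnesium bromide
Product: 3 skipped dienyne (5E)-6,10-dimethylundeca-5,9-dien-2-yne
Conditions: 2 (1.3 equiv), CuI (10 mol %), THF, 0 °C to rt
Reagents that add atoms: none
Why: Copper-catalysed SN2 alkynylation of a primary allylic bromide by an alkynyl Grignard reagent should join C5–C6 at the unhindered CH2 terminus and leave the E alkene untouched.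

Step 2
Reactants: 3 skipped dienyne
Product: 5 E-alkenyl iodide (2E,5E)-2-iodo-6,10-dimethylundeca-2,5,9-triene, via alkenylzirconocene chloride 4 (not isolated)
Conditions: Cp2Zr(H)Cl (2.0 equiv), THF, rt to 45 °C; then I2, THF, −78 to 0 °C
Reagents that add atoms: iodine, II
Why: Syn hydrozirconation of the alkyne followed by iodinolysis with retention should give the E iodoalkene, because excess Cp2Zr(H)Cl equilibrates zirconium onto the less hindered, methyl-bearing carbon (C4) and the trisubstituted alkenes are too hindered to react.

Step 3
Reactants: 5 E-alkenyl iodide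
Product: 6 E-allylic alcohol (2E,6E,9E)-10-iodo-2,6-dimethylundeca-2,6,9-trien-1-ol
Conditions: SeO2 (0.3 equiv), tBuOOH (2 equiv), salicylic acid (0.1 equiv), CH2Cl2, 0 °C to rt, stopped at partial conversion and 5 recovered
Reagents that add atoms: tert-butyl hydroperoxide, CC(C)(C)OO (net oxygen source); selenium dioxide, O=[Se]=O (catalytic oxygen carrier)
Why: Catalytic SeO2 allylic oxidation (ene reaction, then 2,3-sigmatropic shift) should hydroxylate the E-methyl of the terminal, most electron-rich trisubstituted alkene, as it does in polyprenyl chains, while the iodoalkene is deactivated.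

Step 4
Reactants: 6 E-allylic alcohol
Product: 7 allylic bromide (2E,5E,9E)-11-bromo-2-iodo-6,10-dimethylundeca-2,5,9-triene
Conditions: CBr4 (1.3 equiv), PPh3 (1.4 equiv), CH2Cl2, −20 to 0 °C
Reagents that add atoms: carbon tetrabromide, BrC(Br)(Br)Br
Why: The Appel reaction should convert the primary allylic alcohol to the bromide by SN2 displacement of the oxyphosphonium group without allylic transposition or loss of alkene geometry.

Step 5
Reactants: 7 allylic bromide; 8 allylmagnesium bromide
Product: 9 terminal alkene (2E,5E,9E)-2-iodo-6,10-dimethyltetradeca-2,5,9,13-tetraene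
Conditions: 8 (2 equiv), THF, −78 to 0 °C, no copper salt
Reagents that add atoms: none
Why: Uncatalysed allyl–allyl coupling of an allyl Grignard reagent with a primary allylic bromide should form C13–C14 at the CH2Br carbon, and the absence of copper avoids SN2′ attack and leaves the alkenyl iodide alone at this temperature.

Step 6
Reactants: 9 terminal alkene; 10 crotonaldehyde
Product: 11 E-enal (2E,6E,10E,13E)-14-iodo-6,10-dimethylpentadeca-2,6,10,13-tetraenal
Conditions: 10 (6 equiv), second-generation Hoveyda–Grubbs catalyst RuCl2(H2IMes)(=CH-C6H4-2-OiPr) (5 mol %), CH2Cl2, 40 °C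
Reagents that add atoms: none
Why: Olefin cross metathesis should engage only the monosubstituted alkene (the trisubstituted alkenes and the fully substituted iodoalkene are too hindered) and give the thermodynamically favoured E-enal with loss of propene.

Step 7
Reactants: 11 E-enal; 12 dimethyl malonate
Product: 13 Michael adduct dimethyl 2-[(3S,6E,10E,13E)-14-iodo-6,10-dimethyl-1-oxopentadeca-6,10,13-trien-3-yl]malonate
Conditions: 12 (3 equiv), (R)-2-[bis(3,5-bis(trifluoromethyl)phenyl)(trimethylsilyloxy)methyl]pyrrolidine (10 mol %), EtOH, 0 °C
Reagents that add atoms: none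
Why: In this iminium-catalysed asymmetric Michael addition the diaryl(silyloxy)methyl group of the R catalyst should cover one face of the s-trans E-iminium ion, so malonate adds to the open face of the β-carbon, which for this β-alkyl enal gives 1S.

Step 8
Reactants: 13 Michael adduct
Product: 14 dimethyl acetal dimethyl 2-[(3S,6E,10E,13E)-14-iodo-1,1-dimethoxy-6,10-dimethylpentadeca-6,10,13-trien-3-yl]malonate
Conditions: HC(OMe)3 (5 equiv), p-TsOH·H2O (5 mol %), MeOH, rt; NaHCO3 quench
Reagents that add atoms: trimethyl orthoformate, COC(OC)OC; methanol, CO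
Why: Acid-catalysed acetalisation should mask the aldehyde so that the basic steps that follow cannot cause aldol reaction or retro-Michael loss of the malonate.

Step 9
Reactants: 14 dimethyl acetal
Product: 15 malonic half acid (one ester of 14 hydrolysed; mixture at the malonate carbon)
Conditions: KOH (1.05 equiv), MeOH–THF, 0 °C to rt; cold aq KHSO4 to pH 4, rapid extraction
Reagents that add atoms: potassium hydroxide, [K+].[OH-] (oxygen of the new carboxyl group)
Why: Mono-saponification of a malonate diester should stop after one ester because the carboxylate formed deactivates the second, and either diastereotopic ester leads to the same acrylate in the next step.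

Step 10
Reactants: 15 malonic half acid; 16 formaldehyde
Product: 18 acetal acrylate methyl 2-[(3S,6E,10E,13E)-14-iodo-1,1-dimethoxy-6,10-dimethylpentadeca-6,10,13-trien-3-yl]acrylate, via Mannich base 17 (not isolated)
Conditions: 16 (37 % aq, 5 equiv), Et2NH (1.5 equiv), THF, rt then 60 °C
Reagents that add atoms: none
Why: A Mannich reaction at the malonate carbon followed by decarboxylative elimination of diethylamine (decarboxylative methylenation of a malonic half ester) should install the C15=C16 methylene without touching C1, whose hydrogen is only allylic.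

Step 11
Reactants: 18 acetal acrylate
Product: 19 iodo aldehyde methyl 2-[(3S,6E,10E,13E)-14-iodo-6,10-dimethyl-1-oxopentadeca-6,10,13-trien-3-yl]acrylate
Conditions: p-TsOH·H2O (10 mol %), acetone–H2O 10:1, rt
Reagents that add atoms: water, O
Why: Mild acid-catalysed acetal hydrolysis should free the aldehyde while the acrylate, the alkenes and the alkenyl iodide are inert, and C2 carries no stereocentre that could epimerise.

Step 12
Reactants: 19 iodo aldehyde
Product: 21 14-membered trienol methyl 2-[(1S,3RS,4E,7E,11E)-3-hydroxy-4,8,12-trimethylcyclotetradeca-4,7,11-trien-1-yl]acrylate, via alkenylchromium dichloride 20 (not isolated)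
Conditions: CrCl2 (8 equiv), NiCl2 (2 mol %), DMSO–THF 3:1, rt, 19 added by syringe pump to 2 mM
Reagents that add atoms: none
Why: In this Nozaki–Hiyama–Kishi macrocyclisation zerovalent nickel inserts into the alkenyl C–I bond, the alkenyl group passes to trivalent chromium with retention of geometry and adds only to the aldehyde to close C3–C4 at high dilution; the acrylate is tolerated, and the C3 configuration does not matter because it is erased in the next step.

Step 13
Reactants: 21 14-membered trienol
Product: 22 macrocyclic trienone methyl 2-[(1S,4E,7E,11E)-4,8,12-trimethyl-3-oxocyclotetradeca-4,7,11-trien-1-yl]acrylate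
Conditions: Dess–Martin periodinane (1.3 equiv), CH2Cl2, 0 °C to rt
Reagents that add atoms: none
Why: Dess–Martin oxidation should converge both C3 epimers on one enone, whose carbonyl also deactivates C4=C5 toward the electrophilic epoxidation that follows.

Step 14
Reactants: 22 macrocyclic trienone
Product: 23 macrocyclic bis-oxirane enone (1S,7R,8R,11R,12R)-7,8:11,12-diepoxide of 22
Conditions: D-fructose-derived Shi ketone (1,2:4,5-di-O-isopropylidene-β-D-erythro-2,3-hexodiulo-2,6-pyranose, 0.6 equiv), Oxone (2 KHSO5·KHSO4·K2SO4), K2CO3, Bu4NHSO4 (cat.), MeCN–CH2(OMe)2, aq Na2B4O7/Na2EDTA buffer (pH about 10.5), −5 to 0 °C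
Reagents that add atoms: Oxone as potassium peroxymonosulfate, [K+].[O-]S(=O)(=O)OO (oxygen relayed through the dioxirane of the ketone catalyst)
Why: In the Shi asymmetric epoxidation the chiral dioxirane should deliver oxygen through a spiro transition state to the same enantioface of each E-trisubstituted alkene (R at C7, C8, C11 and C12), while the electrophilic oxidant ignores the electron-poor enone and acrylate alkenes.

Step 15
Reactants: 23 macrocyclic bis-oxirane enone
Product: 25 oxa-bridged diol enone (1S,7R,8S,11R,12S)-8,11-epoxy-7,12-dihydroxy enone, via bicyclic epoxonium ion 24 (not isolated)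
Conditions: CSA (10 mol %), H2O (5 equiv), CH2Cl2 (5 mM), −20 to 0 °C; Et3N quench
Reagents that add atoms: water, O
Why: Proposed new method: protonation of the 7,8-oxirane weakens its bond to tertiary C8, the oxygen of the 11,12-oxirane attacks C8 from the rear across the ring to give the oxirane-fused oxolanium (epoxonium) ion 24, and water opens that ion at tertiary C12, again from the rear; the closest known reaction type is the acid-triggered epoxonium cascade of open-chain 1,5-diene bis-epoxides to 2,5-linked oxolane diols, together with transannular oxygen bridging of cyclic 1,5-diene diepoxides, neither of which has been run on a 14-membered cembrane ring with water as the terminating nucleophile. The oxolane (O, C8, C9, C10, C11) closes in the 5-exo-tet mode, and because it spans the carbocycle this one bond creates the 15-oxabicyclo[10.2.1]pentadecane core; no other ring is formed. C8 and C12 are set by inversion in the two SN2-like openings, C7 and C11 keep the configuration given by the Shi epoxidation because their C–O bonds are never broken, and the cis relation across the oxolane follows from these two facts. The step needs the neighbouring oxirane oxygen to reach C8 before water does (water first at C8, then closure of that hydroxyl onto C11, would lead to the trans-oxolane diastereomer), and it needs termination at C12 and not at C11. Both are secured by the head-to-tail methyl pattern (C8 and C12 tertiary, so Markovnikov preference and the five-membered transition state agree only in this direction), by holding water to a few equivalents in a non-nucleophilic solvent, and by the fact that prior hydrolysis of the 11,12-oxirane at C12 frees a C11 hydroxyl that closes onto C8 in the same mode to the same product. The enone and acrylate alkenes are too electron-poor to intercept the cationic centres, and the flexible 14-membered ring lets the C9–C10 tether reach the rear of C8.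

Step 16
Reactants: 25 oxa-bridged diol enone
Product: 26 enone acetate (7-O-acetyl derivative of 25)
Conditions: Ac2O (3 equiv), pyridine, DMAP (5 mol %), CH2Cl2, 0 °C
Reagents that add atoms: acetic anhydride, CC(=O)OC(C)=O
Why: Nucleophile-catalysed acylation should acetylate the only secondary alcohol (C7), since the tertiary C12 carbinol is far slower under these mild conditions.

Step 17
Reactants: 26 enone acetate
Product: 27 target CNP0266699.4 (1S,3S,7R,8S,11R,12S)
Conditions: (R)-2-methyl-CBS-oxazaborolidine (1.0 equiv), catecholborane (3 equiv), toluene–CH2Cl2, −78 °C; MeOH, then pH 7 buffer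
Reagents that add atoms: none
Why: In the Corey–Bakshi–Shibata reduction the R oxazaborolidine should bind the ketone with the 2-methylalkenyl arm as the large group and deliver hydride to the face that gives 3S, and catecholborane at low temperature reduces the enone in the 1,2 sense only, leaving the acetate and the acrylate untouched.

**Compound list**

1 | geranyl bromide, (2E)-1-bromo-3,7-dimethylocta-2,6-diene | CC(C)=CCC/C(C)=C/CBr | starting material
2 | 1-propynylmagnesium bromide | CC#C[Mg]Br | starting material
3 | skipped dienyne, (5E)-6,10-dimethylundeca-5,9-dien-2-yne | CC(C)=CCC/C(C)=C/CC#CC | intermediate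
4 | alkenylzirconocene chloride, chlorobis(cyclopentadienyl)[(2E,5E)-6,10-dimethylundeca-2,5,9-trien-2-yl]zirconium (not isolated) | CC(C)=CCC/C(C)=C/C/C=C(\C)[Zr](Cl)(C1C=CC=C1)C1C=CC=C1 | intermediate
5 | E-alkenyl iodide, (2E,5E)-2-iodo-6,10-dimethylundeca-2,5,9-triene | CC(C)=CCC/C(C)=C/C/C=C(\C)I | intermediate
6 | E-allylic alcohol, (2E,6E,9E)-10-iodo-2,6-dimethylundeca-2,6,9-trien-1-ol | OC/C(C)=C/CC/C(C)=C/C/C=C(\C)I | intermediate
7 | allylic bromide, (2E,5E,9E)-11-bromo-2-iodo-6,10-dimethylundeca-2,5,9-triene | BrC/C(C)=C/CC/C(C)=C/C/C=C(\C)I | intermediate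
8 | allylmagnesium bromide | C=CC[Mg]Br | starting material
9 | terminal alkene, (2E,5E,9E)-2-iodo-6,10-dimethyltetradeca-2,5,9,13-tetraene | C=CCC/C(C)=C/CC/C(C)=C/C/C=C(\C)I | intermediate
10 | crotonaldehyde, (E)-but-2-enal | C/C=C/C=O | starting material
11 | E-enal, (2E,6E,10E,13E)-14-iodo-6,10-dimethylpentadeca-2,6,10,13-tetraenal | O=C/C=C/CC/C(C)=C/CC/C(C)=C/C/C=C(\C)I | intermediate
12 | dimethyl malonate | COC(=O)CC(=O)OC | starting material
13 | Michael adduct, dimethyl 2-[(3S,6E,10E,13E)-14-iodo-6,10-dimethyl-1-oxopentadeca-6,10,13-trien-3-yl]malonate (1S in cembrane numbering) | O=CC[C@@H](C(C(=O)OC)C(=O)OC)CC/C(C)=C/CC/C(C)=C/C/C=C(\C)I | intermediate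
14 | dimethyl acetal of 13 | COC(OC)C[C@@H](C(C(=O)OC)C(=O)OC)CC/C(C)=C/CC/C(C)=C/C/C=C(\C)I | intermediate
15 | malonic half acid of 14 (mixture at the malonate carbon) | COC(OC)C[C@@H](C(C(=O)O)C(=O)OC)CC/C(C)=C/CC/C(C)=C/C/C=C(\C)I | intermediate
16 | formaldehyde | C=O | starting material
17 | Mannich base, 2-(diethylaminomethyl) derivative of 15 (not isolated) | COC(OC)C[C@@H](C(CN(CC)CC)(C(=O)O)C(=O)OC)CC/C(C)=C/CC/C(C)=C/C/C=C(\C)I | intermediate
18 | acetal acrylate, methyl 2-[(3S,6E,10E,13E)-14-iodo-1,1-dimethoxy-6,10-dimethylpentadeca-6,10,13-trien-3-yl]acrylate | COC(OC)C[C@@H](C(=C)C(=O)OC)CC/C(C)=C/CC/C(C)=C/C/C=C(\C)I | intermediate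
19 | iodo aldehyde, methyl 2-[(3S,6E,10E,13E)-14-iodo-6,10-dimethyl-1-oxopentadeca-6,10,13-trien-3-yl]acrylate | O=CC[C@@H](C(=C)C(=O)OC)CC/C(C)=C/CC/C(C)=C/C/C=C(\C)I | intermediate
20 | alkenylchromium dichloride derived from 19 (trivalent chromium; not isolated) | O=CC[C@@H](C(=C)C(=O)OC)CC/C(C)=C/CC/C(C)=C/C/C=C(\C)[Cr](Cl)Cl | intermediate
21 | 14-membered trienol, methyl 2-[(1S,3RS,4E,7E,11E)-3-hydroxy-4,8,12-trimethylcyclotetradeca-4,7,11-trien-1-yl]acrylate | C=C(C(=O)OC)[C@H]1CC/C(C)=C/CC/C(C)=C/C/C=C(\C)C(O)C1 | intermediate
22 | macrocyclic trienone, methyl 2-[(1S,4E,7E,11E)-4,8,12-trimethyl-3-oxocyclotetradeca-4,7,11-trien-1-yl]acrylate | C=C(C(=O)OC)[C@H]1CC/C(C)=C/CC/C(C)=C/C/C=C(\C)C(=O)C1 | intermediate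
23 | macrocyclic bis-oxirane enone, (1S,7R,8R,11R,12R)-7,8:11,12-diepoxide of 22 | C=C(C(=O)OC)[C@H]1CC[C@@]2(C)O[C@@H]2CC[C@@]3(C)O[C@@H]3C/C=C(\C)C(=O)C1 | intermediate
24 | bicyclic epoxonium ion, oxygen bonded to C8, C11 and C12, free C7 hydroxyl (not isolated) | C=C(C(=O)OC)[C@H]1CC[C@@]2(C)[O+]3[C@@H]2CC[C@@]3(C)[C@H](O)C/C=C(\C)C(=O)C1 | intermediate
25 | oxa-bridged diol enone, (1S,7R,8S,11R,12S)-8,11-epoxy-7,12-dihydroxy-3-oxo compound | C=C(C(=O)OC)[C@H]1CC[C@](C)(O)[C@H]2CC[C@](C)(O2)[C@H](O)C/C=C(\C)C(=O)C1 | intermediate
26 | enone acetate, 7-O-acetyl derivative of 25 | C=C(C(=O)OC)[C@H]1CC[C@](C)(O)[C@H]2CC[C@](C)(O2)[C@H](OC(C)=O)C/C=C(\C)C(=O)C1 | intermediate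
27 | CNP0266699.4, (1S,3S,7R,8S,11R,12S) | C=C(C(=O)OC)[C@H]1CC[C@](C)(O)[C@H]2CC[C@](C)(O2)[C@H](OC(C)=O)C/C=C(\C)[C@@H](O)C1 | target

**Totals and risks**

Total step count: 17. Longest linear sequence: 17 steps (1 to 27).

Steps most likely to fail:

1. Step 15 (proposed new method). Capture of the protonated 7,8-oxirane by water before transannular closure, a cascade running in the reverse sense (attack of the 7,8-oxirane oxygen on C12), or acid-induced rearrangement or elimination of the oxiranes could erode or divert the zip inside the macrocycle.
Fallback, from 18 back to 25, using known chemistry: the oxolane is made on the open chain, where this cascade type is established, and the carbocycle is closed afterwards. Shi epoxidation of 18 under the conditions of step 14 (the acetal masks the aldehyde; the acrylate and the iodoalkene are too electron-poor to react) should give the open-chain bis-oxirane acetal F1. CSA in wet CH2Cl2, then THF–H2O, should run the oxirane zip and hydrolyse the acetal in one acidic operation to the oxolane diol iodo aldehyde F2. CrCl2 with catalytic NiCl2 at high dilution, which tolerates free hydroxyl groups, should then close C3–C4 to the oxa-bridged triol F3 (both C3 epimers). MnO2 in CH2Cl2 should oxidise only the allylic C3 carbinol and deliver 25.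

2. Step 14. Reagent control may be incomplete on the macrocycle: the ring conformation may present the mismatched face of one alkene to the dioxirane, or over-oxidation may set in, so that four stereocentres are not set cleanly in one operation.
Fallback, from 19 back to 23: the oxiranes are installed on the open chain, where reagent control is most reliable, and the transannular zip is kept. NaBH4 in MeOH at −40 °C should reduce only the aldehyde of 19 to the iodo alcohol F4; the aldehyde is parked as an alcohol because an acetal could not be removed later without endangering the oxiranes. Shi epoxidation as in step 14 should give the bis-oxirane iodo alcohol F5. Dess–Martin periodinane buffered with NaHCO3 should return the aldehyde as the bis-oxirane iodo aldehyde F6. CrCl2/NiCl2 macrocyclisation as in step 12, toward which trisubstituted oxiranes should be spectators, should give the macrocyclic bis-oxirane carbinol F7 (both C3 epimers), and buffered Dess–Martin oxidation should lead to 23.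

3. Step 17. Facial selectivity may be poor if the conformation of the macrocyclic enone overrides the catalyst.
Fallback, from 26 back to 27: substrate-controlled reduction followed by stereochemical correction. Luche reduction (NaBH4, CeCl3·7H2O, MeOH, −78 °C) should give the C3 carbinols under substrate control; any 3S epimer is 27 itself. The 3R epimer, 3-epi alcohol F8, would be inverted by a Mitsunobu reaction with chloroacetic acid (PPh3, DIAD, toluene, 0 °C; the tertiary C12 carbinol is inert) to the 3S chloroacetate F9. Thiourea with NaHCO3 in EtOH should cleave the chloroacetate selectively in the presence of the C7 acetate and give 27.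

**Further compounds**

F1 | step 15 | open-chain (7R,8R,11R,12R)-bis-oxirane acetal, diepoxide of 18 | COC(OC)C[C@@H](C(=C)C(=O)OC)CC[C@@]1(C)O[C@@H]1CC[C@@]2(C)O[C@@H]2C/C=C(\C)I
F2 | step 15 | open-chain oxolane diol iodo aldehyde (1S,7R,8S,11R,12S) | O=CC[C@@H](C(=C)C(=O)OC)CC[C@](C)(O)[C@H]1CC[C@](C)(O1)[C@H](O)C/C=C(\C)I
F3 | step 15 | oxa-bridged triol, 3-hydroxy analogue of 25 (both C3 epimers) | C=C(C(=O)OC)[C@H]1CC[C@](C)(O)[C@H]2CC[C@](C)(O2)[C@H](O)C/C=C(\C)C(O)C1
F4 | step 14 | iodo alcohol, aldehyde of 19 reduced to the primary alcohol | OCC[C@@H](C(=C)C(=O)OC)CC/C(C)=C/CC/C(C)=C/C/C=C(\C)I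
F5 | step 14 | (7R,8R,11R,12R)-bis-oxirane iodo alcohol | OCC[C@@H](C(=C)C(=O)OC)CC[C@@]1(C)O[C@@H]1CC[C@@]2(C)O[C@@H]2C/C=C(\C)I
F6 | step 14 | (7R,8R,11R,12R)-bis-oxirane iodo aldehyde | O=CC[C@@H](C(=C)C(=O)OC)CC[C@@]1(C)O[C@@H]1CC[C@@]2(C)O[C@@H]2C/C=C(\C)I
F7 | step 14 | macrocyclic bis-oxirane carbinol, 3-hydroxy analogue of 23 (both C3 epimers) | C=C(C(=O)OC)[C@H]1CC[C@@]2(C)O[C@@H]2CC[C@@]3(C)O[C@@H]3C/C=C(\C)C(O)C1
F8 | step 17 | 3-epi alcohol, (3R) epimer of 27 | C=C(C(=O)OC)[C@H]1CC[C@](C)(O)[C@H]2CC[C@](C)(O2)[C@H](OC(C)=O)C/C=C(\C)[C@H](O)C1
F9 | step 17 | (3S)-chloroacetate of 27 | C=C(C(=O)OC)[C@H]1CC[C@](C)(O)[C@H]2CC[C@](C)(O2)[C@H](OC(C)=O)C/C=C(\C)[C@@H](OC(=O)CCl)C1
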